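**Plan**
- Retrosynthetic cuts, in order: C5–Cα of the acrylic acid (Heck); C3–CH2OH back to a C3 ester; C2–C3 of the dihydrofuran ring B (rhodium-carbene C–H insertion); the C3a–C3 arene–diazo carbon bond (Pd coupling of an aryl iodide with ethyl diazoacetate); the O1–CH2 ether; the C7–O bond (Baeyer–Villiger of a formyl group).
- Forward: 5-bromosalicylaldehyde is iodinated, O-alkylated with the 3,4-dimethoxybenzyl group, and its CHO turned into the C7 oxygen. The iodide then becomes the diazoester, ring B is closed, the ester is reduced, and the bromide becomes the acrylic acid.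
- Enabling feature: the C2–H of the O1–CH2–aryl ether is α to O1, benzylic to the electron-rich dimethoxyphenyl ring C, and lies 1,5 to C3. As a carbene, C3 carries ring A as donor and the ester (CH2OH at a higher oxidation level) as acceptor.
- Stereochemistry: C2 (R) comes from the chiral dirhodium tetracarboxylate in the insertion. C3 comes from thermodynamic cis-to-trans epimerization α to the ester, then fixed by reduction. The E alkene comes from the Heck reaction.
- Helpers: the C3 ester (acceptor, reduced in step 8), the O7 acetate (lost in step 7), and I and Br as sequential handles.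

Key step: step 6

Assumption: Rh2(S-PTTL)4 is taken to deliver the 2R configuration, as expected for ortho-benzyloxy aryldiazoacetates; should the sense be opposite, Rh2(R-PTTL)4 is used and nothing else changes.

**Step 1**
Reactants: 1 5-bromo-2-hydroxybenzaldehyde
Product: 2 5-bromo-2-hydroxy-3-iodobenzaldehyde
Conditions: NIS (1.05 equiv), DMF, rt
Reagents that add atoms: N-iodosuccinimide, O=C1CCC(=O)N1I
Why: Electrophilic aromatic iodination; the OH directs ortho (its para position is blocked by Br) and the formyl group directs meta to the same carbon, so iodine should enter only at C3.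

**Step 2**
Reactants: 2 5-bromo-2-hydroxy-3-iodobenzaldehyde; 3 4-(chloromethyl)-1,2-dimethoxybenzene (3,4-dimethoxybenzyl chloride)
Product: 4 5-bromo-2-[(3,4-dimethoxyphenyl)methoxy]-3-iodobenzaldehyde
Conditions: K2CO3 (1.5 equiv), KI (cat.), DMF, 60 °C
Reagents that add atoms: none
Why: Williamson ether synthesis; the acidic phenoxide is alkylated by the reactive benzylic chloride (Finkelstein activation by KI), and with only one OH present there is no regiochemical question.

**Step 3**
Reactants: 4 5-bromo-2-[(3,4-dimethoxyphenyl)methoxy]-3-iodobenzaldehyde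
Product: 6 5-bromo-2-[(3,4-dimethoxyphenyl)methoxy]-3-iodophenol, via aryl formate 5 (not isolated)
Conditions: mCPBA (1.5 equiv), CH2Cl2, 0 °C → rt; aq. NaHCO3 wash; then K2CO3 (cat.), MeOH, rt
Reagents that add atoms: 3-chloroperoxybenzoic acid (mCPBA), O=C(OO)c1cccc(Cl)c1
Why: Baeyer–Villiger (Dakin-type) oxidation; in the Criegee intermediate the ortho-alkoxy aryl group should migrate in preference to hydride to give the formate, which methanolysis cleaves, so the formyl position becomes the future C7–OH with the two catechol oxygens already differentiated.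

**Step 4**
Reactants: 6 5-bromo-2-[(3,4-dimethoxyphenyl)methoxy]-3-iodophenol
Product: 7 5-bromo-2-[(3,4-dimethoxyphenyl)methoxy]-3-iodophenyl acetate
Conditions: Ac2O, pyridine, DMAP (cat.), CH2Cl2, 0 °C → rt
Reagents that add atoms: acetic anhydride, CC(=O)OC(C)=O
Why: O-acylation of the phenol; the acetate removes the O–H that would otherwise undergo carbene O–H insertion in step 6, and it is chosen because it leaves by itself in step 7.

**Step 5**
Reactants: 7 5-bromo-2-[(3,4-dimethoxyphenyl)methoxy]-3-iodophenyl acetate; 8 ethyl diazoacetate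
Product: 9 ethyl 2-{3-acetoxy-5-bromo-2-[(3,4-dimethoxyphenyl)methoxy]phenyl}-2-diazoacetate
Conditions: Pd(PPh3)4 (5 mol%), Et3N (1.5 equiv), Bu4NBr (1 equiv), MeCN, rt
Reagents that add atoms: none
Why: Palladium-catalysed cross-coupling of an aryl iodide with a diazoacetate with retention of the diazo group; zerovalent palladium adds to C–I much faster than to C–Br at room temperature, and the mild amine base leaves acetate and bromide untouched.

**Step 6**
Reactants: 9 ethyl 2-{3-acetoxy-5-bromo-2-[(3,4-dimethoxyphenyl)methoxy]phenyl}-2-diazoacetate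
Product: 10 ethyl (2R,3S)-7-acetoxy-5-bromo-2-(3,4-dimethoxyphenyl)-2,3-dihydro-1-benzofuran-3-carboxylate (2,3-cis)
Conditions: Rh2(S-PTTL)4 (tetrakis[N-phthaloyl-(S)-tert-leucinato]dirhodium, 1 mol%), toluene (0.02 M), −60 °C
Reagents that add atoms: none
Why: The dirhodium carboxylate expels N2 from 9 to give a catalyst-bound donor/acceptor carbene at C3 (ring A donor, CO2Et acceptor), which inserts by a concerted, asynchronous, hydride-transfer-like three-centre transition state into one of the two enantiotopic C–H bonds of the O1–CH2 group. The closest known reaction type is the enantioselective intramolecular 1,5 C–H insertion of ortho-benzyloxy aryldiazoacetates under chiral dirhodium tetracarboxylate catalysis, which gives cis-2-aryl-2,3-dihydrobenzofuran-3-carboxylates. Ring B (O1–C2–C3–C3a–C7a) closes by 1,5-insertion through a six-membered transition state that includes the migrating hydrogen, the preferred mode for such carbenes. C2 (R) is controlled by the chiral pocket of the phthalimido-tert-leucinate ligands, which selects one benzylic hydrogen; C3 is expected to form kinetically cis (S) to the C2 aryl group and is corrected to trans in step 7. The step needs site selectivity for this C–H bond over carbene addition to ring C, carbene dimerization and O–H insertion. This is secured by the double activation of the C2–H (α to O1 and benzylic to the electron-rich ring C), by its 1,5 position, by the absence of any free OH, by the O7 acetate and C5 bromide being geometrically out of reach of C3, and by low temperature and dilution.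

**Step 7**
Reactants: 10 ethyl (2R,3S)-7-acetoxy-5-bromo-2-(3,4-dimethoxyphenyl)-2,3-dihydro-1-benzofuran-3-carboxylate
Product: 12 ethyl (2R,3R)-5-bromo-2-(3,4-dimethoxyphenyl)-7-hydroxy-2,3-dihydro-1-benzofuran-3-carboxylate (2,3-trans), via cis phenol ester 11 (not isolated)
Conditions: NaOEt (2.5 equiv), EtOH, 0 °C → rt; AcOH quench
Reagents that add atoms: none
Why: Base-mediated epimerization α to the ester together with transesterification of the aryl acetate; ethoxide removes the acetyl group as ethyl acetate and reversibly deprotonates C3, and reprotonation should funnel the material to the thermodynamically preferred trans ester, while C2 has no acidic hydrogen and stays R and the matching alkoxide avoids ester scrambling.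

**Step 8**
Reactants: 12 ethyl (2R,3R)-5-bromo-2-(3,4-dimethoxyphenyl)-7-hydroxy-2,3-dihydro-1-benzofuran-3-carboxylate
Product: 13 (2R,3S)-5-bromo-2-(3,4-dimethoxyphenyl)-3-(hydroxymethyl)-2,3-dihydro-1-benzofuran-7-ol
Conditions: LiBH4 (3 equiv), THF, 0 °C → rt; aq. NH4Cl
Reagents that add atoms: none
Why: Hydride reduction of the ester to the primary alcohol; LiBH4 leaves the aryl bromide and the benzylic ether alone, C3 is no longer epimerizable afterwards, and its descriptor changes from R to S only through the priority change from CO2Et to CH2OH.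

**Step 9**
Reactants: 13 (2R,3S)-5-bromo-2-(3,4-dimethoxyphenyl)-3-(hydroxymethyl)-2,3-dihydro-1-benzofuran-7-ol; 14 prop-2-enoic acid (acrylic acid)
Product: 15 (2E)-3-[(2R,3S)-2-(3,4-dimethoxyphenyl)-7-hydroxy-3-(hydroxymethyl)-2,3-dihydro-1-benzofuran-5-yl]prop-2-enoic acid
Conditions: Pd(OAc)2 (5 mol%), P(o-tol)3 (12 mol%), Et3N (4 equiv), DMF, 100 °C; then dilute aq. HCl, 0 °C
Reagents that add atoms: none
Why: Mizoroki–Heck reaction; oxidative addition into C5–Br, syn insertion of acrylic acid with aryl transfer to the β-carbon and syn β-hydride elimination should give the E-acrylic acid directly, with free phenol, alcohol and acid tolerated under amine base and the two stereocentres untouched.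

**Compound list**
1 | 5-bromo-2-hydroxybenzaldehyde | O=Cc1cc(Br)ccc1O | starting material
2 | 5-bromo-2-hydroxy-3-iodobenzaldehyde | O=Cc1cc(Br)cc(I)c1O | intermediate
3 | 4-(chloromethyl)-1,2-dimethoxybenzene | COc1ccc(CCl)cc1OC | starting material
4 | 5-bromo-2-[(3,4-dimethoxyphenyl)methoxy]-3-iodobenzaldehyde | COc1ccc(COc2c(I)cc(Br)cc2C=O)cc1OC | intermediate
5 | 5-bromo-2-[(3,4-dimethoxyphenyl)methoxy]-3-iodophenyl formate (not isolated) | COc1ccc(COc2c(I)cc(Br)cc2OC=O)cc1OC | intermediate
6 | 5-bromo-2-[(3,4-dimethoxyphenyl)methoxy]-3-iodophenol | COc1ccc(COc2c(I)cc(Br)cc2O)cc1OC | intermediate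
7 | 5-bromo-2-[(3,4-dimethoxyphenyl)methoxy]-3-iodophenyl acetate | COc1ccc(COc2c(I)cc(Br)cc2OC(C)=O)cc1OC | intermediate
8 | ethyl diazoacetate | CCOC(=O)C=[N+]=[N-] | starting material
9 | ethyl 2-{3-acetoxy-5-bromo-2-[(3,4-dimethoxyphenyl)methoxy]phenyl}-2-diazoacetate | CCOC(=O)C(=[N+]=[N-])c1cc(Br)cc(OC(C)=O)c1OCc1ccc(OC)c(OC)c1 | intermediate
10 | ethyl (2R,3S)-7-acetoxy-5-bromo-2-(3,4-dimethoxyphenyl)-2,3-dihydro-1-benzofuran-3-carboxylate | COc1ccc([C@@H]2Oc3c(OC(C)=O)cc(Br)cc3[C@@H]2C(=O)OCC)cc1OC | intermediate
11 | ethyl (2R,3S)-5-bromo-2-(3,4-dimethoxyphenyl)-7-hydroxy-2,3-dihydro-1-benzofuran-3-carboxylate (not isolated) | COc1ccc([C@@H]2Oc3c(O)cc(Br)cc3[C@@H]2C(=O)OCC)cc1OC | intermediate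
12 | ethyl (2R,3R)-5-bromo-2-(3,4-dimethoxyphenyl)-7-hydroxy-2,3-dihydro-1-benzofuran-3-carboxylate | COc1ccc([C@@H]2Oc3c(O)cc(Br)cc3[C@H]2C(=O)OCC)cc1OC | intermediate
13 | (2R,3S)-5-bromo-2-(3,4-dimethoxyphenyl)-3-(hydroxymethyl)-2,3-dihydro-1-benzofuran-7-ol | COc1ccc([C@@H]2Oc3c(O)cc(Br)cc3[C@H]2CO)cc1OC | intermediate
14 | prop-2-enoic acid | C=CC(=O)O | starting material
15 | (2E)-3-[(2R,3S)-2-(3,4-dimethoxyphenyl)-7-hydroxy-3-(hydroxymethyl)-2,3-dihydro-1-benzofuran-5-yl]prop-2-enoic acid | COc1ccc([C@@H]2Oc3c(O)cc(/C=C/C(=O)O)cc3[C@H]2CO)cc1OC | target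

**Totals**
Total step count: 9. Longest linear sequence: 9 steps (1 to 15).

**Steps most likely to fail**

Step 5. The coupling at the C–I bond flanked by the bulky benzyloxy group may be sluggish, so that palladium-induced loss of N2 from ethyl diazoacetate and carbene dimerization take over, or some reaction occurs at C–Br. The fallback sets out from 7. A Negishi coupling with the Reformatsky reagent BrZnCH2CO2Et (Pd2(dba)3, XPhos, THF, rt, 1.05 equiv of the zinc reagent so that C–Br is kept) should give ethyl 2-{3-acetoxy-5-bromo-2-[(3,4-dimethoxyphenyl)methoxy]phenyl}acetate F1. Regitz diazo transfer (4-acetamidobenzenesulfonyl azide, DBU, MeCN, 0 °C → rt) then returns to the route at 9.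

Step 6. The catalyst alone may discriminate poorly between the two enantiotopic benzylic hydrogens, or cis/trans control may erode. The fallback moves stereocontrol to a chiral auxiliary and sets out from 7. Coupling under the step 5 conditions with the lactamide-derived diazoacetate 1-oxo-1-(pyrrolidin-1-yl)propan-2-yl 2-diazoacetate F2 (prepared beforehand from the corresponding lactic acid pyrrolidide by standard diazoacetylation) should give the aryldiazoacetate 1-oxo-1-(pyrrolidin-1-yl)propan-2-yl 2-{3-acetoxy-5-bromo-2-[(3,4-dimethoxyphenyl)methoxy]phenyl}-2-diazoacetate F3. Its insertion with Rh2(S-DOSP)4 (CH2Cl2, rt) is expected to give directly the trans ester 1-oxo-1-(pyrrolidin-1-yl)propan-2-yl (2R,3R)-7-acetoxy-5-bromo-2-(3,4-dimethoxyphenyl)-2,3-dihydro-1-benzofuran-3-carboxylate F4 (the auxiliary enantiomer that furnishes the 2R,3R ester is the one used). LiBH4 (THF, rt) then removes the auxiliary and the acetate and returns to the route at 13, bypassing step 7.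

Step 9. The free phenoxide and carboxylate may deactivate the catalyst, the electron-rich bromide may react incompletely or be reduced, and acrylic acid may polymerize at 100 °C. The fallback sets out from 13. Suzuki–Miyaura coupling with ethyl (E)-3-(4,4,5,5-tetramethyl-1,3,2-dioxaborolan-2-yl)prop-2-enoate (Pd(dppf)Cl2, K2CO3, dioxane/H2O, 80 °C) should give ethyl (2E)-3-[(2R,3S)-2-(3,4-dimethoxyphenyl)-7-hydroxy-3-(hydroxymethyl)-2,3-dihydro-1-benzofuran-5-yl]prop-2-enoate F5 with the alkene geometry carried in by the boronate. Saponification (LiOH, THF/H2O, rt; mild acidification) then returns to the route at 15.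

**Further compounds**
F1 | step 5 | ethyl 2-{3-acetoxy-5-bromo-2-[(3,4-dimethoxyphenyl)methoxy]phenyl}acetate | CCOC(=O)Cc1cc(Br)cc(OC(C)=O)c1OCc1ccc(OC)c(OC)c1
F2 | step 6 | 1-oxo-1-(pyrrolidin-1-yl)propan-2-yl 2-diazoacetate (one enantiomer; the auxiliary is drawn without its configuration throughout F2–F4) | CC(OC(=O)C=[N+]=[N-])C(=O)N1CCCC1
F3 | step 6 | 1-oxo-1-(pyrrolidin-1-yl)propan-2-yl 2-{3-acetoxy-5-bromo-2-[(3,4-dimethoxyphenyl)methoxy]phenyl}-2-diazoacetate | CC(OC(=O)C(=[N+]=[N-])c1cc(Br)cc(OC(C)=O)c1OCc1ccc(OC)c(OC)c1)C(=O)N1CCCC1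
F4 | step 6 | 1-oxo-1-(pyrrolidin-1-yl)propan-2-yl (2R,3R)-7-acetoxy-5-bromo-2-(3,4-dimethoxyphenyl)-2,3-dihydro-1-benzofuran-3-carboxylate | COc1ccc([C@@H]2Oc3c(OC(C)=O)cc(Br)cc3[C@H]2C(=O)OC(C)C(=O)N2CCCC2)cc1OC
F5 | step 9 | ethyl (2E)-3-[(2R,3S)-2-(3,4-dimethoxyphenyl)-7-hydroxy-3-(hydroxymethyl)-2,3-dihydro-1-benzofuran-5-yl]prop-2-enoate | COc1ccc([C@@H]2Oc3c(O)cc(/C=C/C(=O)OCC)cc3[C@H]2CO)cc1OC
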